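The cyclohexene ring (C1 carries C7H2OBz, C2 is the olefinic CH, C3–C6 are oxygenated) is read as D-glucose with C6 bonded to C1: the all-trans triad C3/C4/C5 is glucose C2/C3/C4 and the C5 benzoate sits on glucose O4. The key step, a Ferrier carbocyclization of a methyl 6-deoxyhex-5-enopyranoside, exploits that the six ring atoms form one unbranched hexose chain; it opens the pyranose and closes the carbocycle in one operation without touching the triad. The precursor draws its 4-O-benzoate and its 6-bromide from one Hanessian–Hullar opening of a 4,6-benzylidene acetal. Dehydration, Baylis–Hillman hydroxymethylation (C7) and a C4-hydroxyl-directed reduction (C6) complete the target.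

Key step: step 4

Remark: glucose locants are used for 1–5. From 6 on, the Why lines use the target locants (glucose C6, C1, C2, C3, C4, C5 = target C1, C2, C3, C4, C5, C6), while locants inside compound names follow IUPAC rules.

Step 1
Reactants: 1 methyl 4,6-O-[(R)-benzylidene]-α-D-glucopyranoside
Product: 2 methyl 2,3-di-O-benzyl-4,6-O-[(R)-benzylidene]-α-D-glucopyranoside
Conditions: NaH, BnBr, Bu4NI (cat.), DMF, 0 °C to rt
Reagents that add atoms: benzyl bromide, BrCc1ccccc1
Why: Williamson etherification of the only two free hydroxyls (O2 and O3) under conditions to which the acetal and the glycoside are inert, so that no stereocentre is touched.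

Step 2
Reactants: 2 methyl 2,3-di-O-benzyl-4,6-O-[(R)-benzylidene]-α-D-glucopyranoside
Product: 3 methyl 4-O-benzoyl-2,3-di-O-benzyl-6-bromo-6-deoxy-α-D-glucopyranoside
Conditions: NBS, BaCO3, CCl4, reflux
Reagents that add atoms: N-bromosuccinimide, O=C1CCC(=O)N1Br
Why: Hanessian–Hullar reaction, in which radical bromination of the doubly activated acetal C–H, ionisation and attack of bromide at the primary C6 should leave the benzoate on the secondary O4 (the ring ester of the target), with C4 and C5 unchanged because no bond to them is broken.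

Step 3
Reactants: 3 methyl 4-O-benzoyl-2,3-di-O-benzyl-6-bromo-6-deoxy-α-D-glucopyranoside
Product: 4 methyl 4-O-benzoyl-2,3-di-O-benzyl-6-deoxy-α-D-xylo-hex-5-enopyranoside
Conditions: AgF, pyridine, rt, dark
Reagents that add atoms: none
Why: Silver-assisted E2 dehydrobromination across C5–C6 should give the exocyclic enol ether in a medium too weakly basic to move or cleave the 4-O-benzoate, the C5 stereocentre being given up on purpose and rebuilt in step 9.

Step 4
Reactants: 4 methyl 4-O-benzoyl-2,3-di-O-benzyl-6-deoxy-α-D-xylo-hex-5-enopyranoside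
Product: 6 (2S,3R,4S,5S)-2-benzoyloxy-3,4-bis(benzyloxy)-5-hydroxycyclohexan-1-one, via acyclic 6-mercurio-5-keto aldehyde 5 (not isolated)
Conditions: Hg(OCOCF3)2 (10 mol %), acetone–H2O, rt
Reagents that add atoms: water, O
Why: Divalent mercury adds to C6 and water to C5 of the electron-rich enol ether, the hemiketal collapses, methanol leaves the liberated hemiacetal, and the α-mercurio keto aldehyde 5 closes by intramolecular aldol addition of C6 to C1, which frees the mercury salt for the next turnover. This is the Ferrier carbocyclization, a known reaction of hex-5-enopyranosides that tolerates ester protection. The six-membered carbocycle is closed in the 6-(enolendo)-exo-trig mode. The one new stereocentre, the carbinol at former C1, should form axial and cis to O2 through a chair-like transition state in which mercury bridges the two carbonyl oxygens, and it is erased in step 5, so its configuration is not critical. The step needs a regiodefined enolate, and the metal on C6 secures it: the ketone is never enolised towards C4, so the benzoyloxy-bearing C4 is not epimerised, O3 is not eliminated, and glucose C2–C4 pass unchanged into target C3–C5. Chemoselectivity rests on the enol ether being the only strong π-nucleophile, the benzyl ethers and the benzoate being inert to aqueous acetone at room temperature.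

Step 5
Reactants: 6 (2S,3R,4S,5S)-2-benzoyloxy-3,4-bis(benzyloxy)-5-hydroxycyclohexan-1-one
Product: 8 (4S,5R,6S)-6-benzoyloxy-4,5-bis(benzyloxy)cyclohex-2-en-1-one, via secondary mesylate 7 (not isolated)
Conditions: MsCl, Et3N, CH2Cl2, 0 °C to rt
Reagents that add atoms: none
Why: Mesylation of the only free hydroxyl followed by E1cB loss of methanesulfonate across C1–C2 should give the conjugated enone from either carbinol epimer, the short exposure to Et3N sparing the C5–H next to the ketone.

Step 6
Reactants: 8 (4S,5R,6S)-6-benzoyloxy-4,5-bis(benzyloxy)cyclohex-2-en-1-one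
Product: 9 (4S,5R,6S)-6-benzoyloxy-4,5-bis(benzyloxy)-2-(hydroxymethyl)cyclohex-2-en-1-one
Conditions: aq. HCHO, DMAP, THF, rt
Reagents that add atoms: formaldehyde, C=O
Why: Morita–Baylis–Hillman reaction, in which DMAP adds reversibly to C2, the enolate takes up formaldehyde at C1 and DMAP is expelled, which installs C7 without creating a stereocentre and with a nucleophile too weakly basic to enolise the ketone towards C5.

Step 7
Reactants: 9 (4S,5R,6S)-6-benzoyloxy-4,5-bis(benzyloxy)-2-(hydroxymethyl)cyclohex-2-en-1-one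
Product: 10 [(3S,4R,5S)-5-benzoyloxy-3,4-bis(benzyloxy)-6-oxocyclohex-1-en-1-yl]methyl benzoate
Conditions: BzCl, pyridine, CH2Cl2, 0 °C
Reagents that add atoms: benzoyl chloride, O=C(Cl)c1ccccc1
Why: Pyridine-mediated O-acylation of the single free hydroxyl, a primary allylic one, so that no question of selectivity arises.

Step 8
Reactants: 10 [(3S,4R,5S)-5-benzoyloxy-3,4-bis(benzyloxy)-6-oxocyclohex-1-en-1-yl]methyl benzoate
Product: 11 [(3S,4R,5S)-5-benzoyloxy-3,4-dihydroxy-6-oxocyclohex-1-en-1-yl]methyl benzoate
Conditions: BCl3, CH2Cl2, −78 °C; then MeOH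
Reagents that add atoms: none
Why: Lewis acid ether cleavage, in which BCl3 binds the two benzyl ether oxygens and chloride takes the benzyl groups, while the esters survive at −78 °C and the conjugated ketone disfavours ionisation at the allylic C3 and C7, which is why debenzylation precedes the reduction.

Step 9
Reactants: 11 [(3S,4R,5S)-5-benzoyloxy-3,4-dihydroxy-6-oxocyclohex-1-en-1-yl]methyl benzoate
Product: 13 [(3S,4R,5R,6R)-5-benzoyloxy-3,4,6-trihydroxycyclohex-1-en-1-yl]methyl benzoate, via O4-bound diacetoxyborohydride 12 (not isolated)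
Conditions: Me4NBH(OAc)3, MeCN–AcOH, −20 °C; aq. NaHCO3 work-up
Reagents that add atoms: none
Why: Evans–Saksena reduction, in which the C4 hydroxyl (β to the ketone) replaces an acetate on boron and the bound hydride should reach C6 from the C4–O face through the ring-flipped half-chair (C5–OBz axial and anti to the incoming hydride), which sets C6 as R with its hydroxyl anti to C4–OH and cis to C5–OBz, the free reagent being too weak to reduce the enone on its own.

Compound list
1 | methyl 4,6-O-[(R)-benzylidene]-α-D-glucopyranoside | CO[C@H]1O[C@@H]2CO[C@@H](c3ccccc3)O[C@H]2[C@H](O)[C@H]1O | starting material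
2 | methyl 2,3-di-O-benzyl-4,6-O-[(R)-benzylidene]-α-D-glucopyranoside | CO[C@H]1O[C@@H]2CO[C@@H](c3ccccc3)O[C@H]2[C@H](OCc2ccccc2)[C@H]1OCc1ccccc1 | intermediate
3 | methyl 4-O-benzoyl-2,3-di-O-benzyl-6-bromo-6-deoxy-α-D-glucopyranoside | CO[C@H]1O[C@H](CBr)[C@@H](OC(=O)c2ccccc2)[C@H](OCc2ccccc2)[C@H]1OCc1ccccc1 | intermediate
4 | methyl 4-O-benzoyl-2,3-di-O-benzyl-6-deoxy-α-D-xylo-hex-5-enopyranoside | CO[C@H]1OC(=C)[C@@H](OC(=O)c2ccccc2)[C@H](OCc2ccccc2)[C@H]1OCc1ccccc1 | intermediate
5 | 4-O-benzoyl-2,3-di-O-benzyl-6-deoxy-6-(trifluoroacetoxymercurio)-D-xylo-hexos-5-ulose, open chain | O=C[C@H](OCc1ccccc1)[C@@H](OCc1ccccc1)[C@H](OC(=O)c1ccccc1)C(=O)C[Hg]OC(=O)C(F)(F)F | intermediate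
6 | (2S,3R,4S,5S)-2-benzoyloxy-3,4-bis(benzyloxy)-5-hydroxycyclohexan-1-one | O=C1C[C@H](O)[C@H](OCc2ccccc2)[C@@H](OCc2ccccc2)[C@@H]1OC(=O)c1ccccc1 | intermediate
7 | 5-O-methanesulfonate of 6 | O=C1C[C@H](OS(C)(=O)=O)[C@H](OCc2ccccc2)[C@@H](OCc2ccccc2)[C@@H]1OC(=O)c1ccccc1 | intermediate
8 | (4S,5R,6S)-6-benzoyloxy-4,5-bis(benzyloxy)cyclohex-2-en-1-one | O=C1C=C[C@H](OCc2ccccc2)[C@@H](OCc2ccccc2)[C@@H]1OC(=O)c1ccccc1 | intermediate
9 | (4S,5R,6S)-6-benzoyloxy-4,5-bis(benzyloxy)-2-(hydroxymethyl)cyclohex-2-en-1-one | O=C1C(CO)=C[C@H](OCc2ccccc2)[C@@H](OCc2ccccc2)[C@@H]1OC(=O)c1ccccc1 | intermediate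
10 | [(3S,4R,5S)-5-benzoyloxy-3,4-bis(benzyloxy)-6-oxocyclohex-1-en-1-yl]methyl benzoate | O=C1C(COC(=O)c2ccccc2)=C[C@H](OCc2ccccc2)[C@@H](OCc2ccccc2)[C@@H]1OC(=O)c1ccccc1 | intermediate
11 | [(3S,4R,5S)-5-benzoyloxy-3,4-dihydroxy-6-oxocyclohex-1-en-1-yl]methyl benzoate | O=C1C(COC(=O)c2ccccc2)=C[C@H](O)[C@@H](O)[C@@H]1OC(=O)c1ccccc1 | intermediate
12 | tetramethylammonium diacetoxy(hydrido)borate bound through O4 of 11 | O=C1C(COC(=O)c2ccccc2)=C[C@H](O)[C@@H](O[BH-](OC(C)=O)OC(C)=O)[C@@H]1OC(=O)c1ccccc1.C[N+](C)(C)C | intermediate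
13 | [(3S,4R,5R,6R)-5-benzoyloxy-3,4,6-trihydroxycyclohex-1-en-1-yl]methyl benzoate | O=C(OCC1=C[C@H](O)[C@@H](O)[C@H](OC(=O)c2ccccc2)[C@@H]1O)c1ccccc1 | target

Total step count: 9. Longest linear sequence: 9 steps (fully linear from 1).

Steps most likely to fail

Step 9. The ring flip that brings the boron-bound hydride over the ketone may cost too much, so that delivery becomes slow and undirected axial attack erodes the facial selectivity at C6. The fallback replaces direction by inversion and sets out from 10. Luche reduction (NaBH4, CeCl3·7H2O, MeOH, −78 °C) should give, by axial attack on the all-equatorial half-chair, the C6-epimeric allylic alcohol F1. A Mitsunobu reaction with chloroacetic acid (PPh3, DIAD, toluene, 0 °C) inverts C6 to the (6R)-chloroacetate F2. Thiourea and NaHCO3 in EtOH remove the chloroacetyl group beside the benzoates to give the 3,4-di-O-benzyl ether of the target F3. BCl3 (CH2Cl2, −78 °C, then MeOH) brings the fallback back to the route at 13.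

Step 6. Enolisation towards C5 with loss of the C4 benzyloxy group and aromatisation, or a stalled addition of DMAP to the hindered C2, may consume the enone. The fallback replaces organocatalysis by cross-coupling and sets out from 8. I2 and pyridine in CH2Cl2 (addition–elimination α-iodination) should give the 2-iodoenone F4. A Stille coupling with Bu3SnCH2OH (Pd(PPh3)4, dioxane, 80 °C) comes back to the route at 9.

Step 2. Hydrogen abstraction at the benzyl ether CH2 groups may compete with abstraction at the acetal carbon. The fallback changes the order of events and sets out from 1. The same NBS/BaCO3 opening on the free diol should give methyl 4-O-benzoyl-6-bromo-6-deoxy-α-D-glucopyranoside F5. Acid-catalysed benzylation with benzyl 2,2,2-trichloroacetimidate (TfOH cat., CH2Cl2–cyclohexane, 0 °C), which does not move the ester, comes back to the route at 3.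

Further compounds
F1 | step 9 | [(3S,4R,5R,6S)-5-benzoyloxy-3,4-bis(benzyloxy)-6-hydroxycyclohex-1-en-1-yl]methyl benzoate | O[C@H]1C(COC(=O)c2ccccc2)=C[C@H](OCc2ccccc2)[C@@H](OCc2ccccc2)[C@@H]1OC(=O)c1ccccc1
F2 | step 9 | [(3S,4R,5R,6R)-5-benzoyloxy-3,4-bis(benzyloxy)-6-(chloroacetoxy)cyclohex-1-en-1-yl]methyl benzoate | O=C(CCl)O[C@@H]1C(COC(=O)c2ccccc2)=C[C@H](OCc2ccccc2)[C@@H](OCc2ccccc2)[C@@H]1OC(=O)c1ccccc1
F3 | step 9 | [(3S,4R,5R,6R)-5-benzoyloxy-3,4-bis(benzyloxy)-6-hydroxycyclohex-1-en-1-yl]methyl benzoate | O[C@@H]1C(COC(=O)c2ccccc2)=C[C@H](OCc2ccccc2)[C@@H](OCc2ccccc2)[C@@H]1OC(=O)c1ccccc1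
F4 | step 6 | (4S,5R,6S)-6-benzoyloxy-4,5-bis(benzyloxy)-2-iodocyclohex-2-en-1-one | O=C1C(I)=C[C@H](OCc2ccccc2)[C@@H](OCc2ccccc2)[C@@H]1OC(=O)c1ccccc1
F5 | step 2 | methyl 4-O-benzoyl-6-bromo-6-deoxy-α-D-glucopyranoside | CO[C@H]1O[C@H](CBr)[C@@H](OC(=O)c2ccccc2)[C@H](O)[C@H]1O
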